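**Retrosynthetic overview**
- Bonannione A comes from its 4′-O-silyl ether by buffered desilylation; nothing else is protected.
- Rings C and A are closed last, in one pot, from an acyclic δ-hydroxy polyketide chain: acid closes the pyranone (ring C, O1–C8a), then heat generates an acylketene that closes the phloroglucinol (ring A, C4a–C5) by 6π-electrocyclisation.
- The chain is assembled at C8–C8a by γ-acylation of the dianion of tert-butyl 2-geranylacetoacetate with an (S)-configured 6-aryl-4-methoxy-5,6-dihydropyran-2-one, which is ring-opened in the process.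
- That lactone, carrying ring B and the only stereocentre, comes from an asymmetric hetero-Diels–Alder reaction of 4-silyloxybenzaldehyde with Brassard's diene; the C–O bond at that carbon is never broken afterwards.

Assumption: the (R,R)-TADDOL catalyst (and (S)-BINOL in the fallback) is taken to direct attack to the Si face of the aldehyde, giving the (S)-lactone; if the sense proves opposite, the other catalyst enantiomer is used.

**Step 1**
Reactants: 1 tert-butyl acetoacetate; 2 geranyl bromide
Product: 3 tert-butyl 2-[(2E)-3,7-dimethylocta-2,6-dien-1-yl]-3-oxobutanoate (tert-butyl 2-geranylacetoacetate; racemic at C2)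
Conditions: NaH (1.0 equiv), THF, 0 °C; then 2 (0.9 equiv), 0 → 23 °C
Reagents that add atoms: none
Why: Acetoacetic ester C-alkylation of the sodium enolate by SN2 at the primary allylic bromide keeps the E-alkene, and the C2 centre is irrelevant because it becomes sp2 later.

**Step 2**
Reactants: 4 methyl (E)-3-methoxybut-2-enoate
Product: 5 Brassard diene, (E)-1,3-dimethoxy-1-(trimethylsilyloxy)buta-1,3-diene
Conditions: LiN(iPr)2 (1.1 equiv), THF, −78 °C; then Me3SiCl, −78 → 0 °C; distil
Reagents that add atoms: chlorotrimethylsilane, C[Si](C)(C)Cl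
Why: γ-Deprotonation of the vinylogous ester and O-silylation of the dienolate gives the silyl ketene acetal diene (silyl dienol ether formation).

**Step 3**
Reactants: 6 4-(tert-butyldimethylsilyloxy)benzaldehyde; 5 Brassard diene
Product: 8 (6S)-6-[4-(tert-butyldimethylsilyloxy)phenyl]-4-methoxy-5,6-dihydro-2H-pyran-2-one, via cycloadduct 7 (not isolated)
Conditions: (4R,5R)-2,2-dimethyl-α,α,α′,α′-tetra(1-naphthyl)-1,3-dioxolane-4,5-dimethanol [(R,R)-1-naphthyl-TADDOL] (20 mol %), PhMe, −40 °C, 48 h; then CF3CO2H (cat.), CH2Cl2, 0 °C; recrystallise to ≥98% ee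
Reagents that add atoms: none
Why: Hydrogen-bond-catalysed asymmetric hetero-Diels–Alder reaction of a Brassard diene, in which the diol shields one aldehyde face so that Si-face attack sets C6 as S, and collapse of the cyclic ortho ester 7 gives the lactone.

**Step 4**
Reactants: 3 tert-butyl 2-geranylacetoacetate; 8 (S)-lactone
Product: 10 tert-butyl (6E,9S)-9-[4-(tert-butyldimethylsilyloxy)phenyl]-2-[(2E)-3,7-dimethylocta-2,6-dien-1-yl]-9-hydroxy-7-methoxy-3,5-dioxonon-6-enoate (open-chain; epimers at C2), via dilithium dianion 9 (not isolated)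
Conditions: 3 (2.2 equiv), LiN(iPr)2 (4.5 equiv), THF, −78 → 0 °C; then 8 (1.0 equiv), −78 → −30 °C; AcOH, −78 °C; pH 7 work-up
Reagents that add atoms: none
Why: γ-Acylation of a Weiler dianion by a lactone (Claisen-type 1,2-addition with ring opening) is favoured over conjugate addition because the β-methoxy group deactivates the β-carbon, and the carbinol stereocentre is not involved.

**Step 5**
Reactants: 10 open-chain δ-hydroxy polyketide
Product: 13 (2S)-2-[4-(tert-butyldimethylsilyloxy)phenyl]-6-[(2E)-3,7-dimethylocta-2,6-dien-1-yl]-5,7-dihydroxy-2,3-dihydro-4H-chromen-4-one, via dihydropyranone keto ester 11 (not isolated), via acylketene 12 (not isolated)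
Conditions: PPTS (0.2 equiv), H2O (2 equiv), PhMe, 40 °C, 2 h; then 2,6-lutidine (0.3 equiv), xylenes (0.005 M), 135 °C, slow distillation of solvent, 4 h
Reagents that add atoms: water, O
Why: Proposed new method: mild acid lets the C9 hydroxyl of 10 add to the C5 ketone and the lactol lose water and then methanol (an intramolecular Stork–Danheiser-type vinylogous-ester transposition, closest precedent the acid cyclodehydration of δ-hydroxy β-alkoxy enones to 2,3-dihydro-4H-pyran-4-ones), which fixes O1–C8a (flavanone numbering) without touching the C2–O bond so that S is retained, after which heat expels tert-butanol from the β-keto ester to give acylketene 12, whose dienylketene tautomer closes by 6π-electrocyclisation onto the pyranone α-carbon and enolises to the phloroglucinol ring as in the last stage of a Danheiser benzannulation, while the ring oxygen already in place blocks the usual 2-pyranone trap and forces 6- rather than 8-geranyl regiochemistry.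

**Step 6**
Reactants: 13 silyl-protected flavanone
Product: 14 bonannione A, (2S)-6-geranyl-5,7-dihydroxy-2-(4-hydroxyphenyl)-2,3-dihydro-4H-chromen-4-one
Conditions: Bu4NF (1.2 equiv), AcOH (1.5 equiv), THF, 0 °C, 30 min
Reagents that add atoms: none
Why: Fluoride-induced cleavage of the aryl silyl ether, buffered with acetic acid so that no phenoxide-driven retro-oxa-Michael ring opening can racemise C2.

**Compound list**
1 | tert-butyl acetoacetate | CC(=O)CC(=O)OC(C)(C)C | starting material
2 | geranyl bromide, (2E)-1-bromo-3,7-dimethylocta-2,6-diene | CC(C)=CCC/C(C)=C/CBr | starting material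
3 | tert-butyl 2-[(2E)-3,7-dimethylocta-2,6-dien-1-yl]-3-oxobutanoate (racemic) | CC(=O)C(C/C=C(\C)CCC=C(C)C)C(=O)OC(C)(C)C | intermediate
4 | methyl (E)-3-methoxybut-2-enoate | CO/C(C)=C/C(=O)OC | starting material
5 | Brassard diene, (E)-1,3-dimethoxy-1-(trimethylsilyloxy)buta-1,3-diene | C=C(OC)/C=C(\OC)O[Si](C)(C)C | intermediate
6 | 4-(tert-butyldimethylsilyloxy)benzaldehyde | O=Cc1ccc(O[Si](C)(C)C(C)(C)C)cc1 | starting material
7 | (6S)-6-[4-(tert-butyldimethylsilyloxy)phenyl]-2,4-dimethoxy-2-(trimethylsilyloxy)-5,6-dihydro-2H-pyran (C2 unassigned) | COC1(O[Si](C)(C)C)C=C(OC)C[C@@H](c2ccc(O[Si](C)(C)C(C)(C)C)cc2)O1 | intermediate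
8 | (6S)-6-[4-(tert-butyldimethylsilyloxy)phenyl]-4-methoxy-5,6-dihydro-2H-pyran-2-one | O=C1C=C(OC)C[C@@H](c2ccc(O[Si](C)(C)C(C)(C)C)cc2)O1 | intermediate
9 | dilithium 2,4-dianion of 3 (enolate at C2, carbanion at C4) | [Li+].[Li+].[CH2-]C(=O)[C-](C/C=C(\C)CCC=C(C)C)C(=O)OC(C)(C)C | intermediate
10 | tert-butyl (6E,9S)-9-[4-(tert-butyldimethylsilyloxy)phenyl]-2-[(2E)-3,7-dimethylocta-2,6-dien-1-yl]-9-hydroxy-7-methoxy-3,5-dioxonon-6-enoate (C2 epimers) | CC(C)=CCC/C(C)=C/CC(C(=O)OC(C)(C)C)C(=O)CC(=O)/C=C(/OC)C[C@@H](c1ccc(O[Si](C)(C)C(C)(C)C)cc1)O | intermediate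
11 | tert-butyl 4-{(2S)-2-[4-(tert-butyldimethylsilyloxy)phenyl]-4-oxo-3,4-dihydro-2H-pyran-6-yl}-2-[(2E)-3,7-dimethylocta-2,6-dien-1-yl]-3-oxobutanoate (C2 epimers) | CC(C)=CCC/C(C)=C/CC(C(=O)OC(C)(C)C)C(=O)CC1=CC(=O)C[C@@H](c2ccc(O[Si](C)(C)C(C)(C)C)cc2)O1 | intermediate
12 | (2S)-2-[4-(tert-butyldimethylsilyloxy)phenyl]-6-{3-[(2E)-3,7-dimethylocta-2,6-dien-1-yl]-2,4-dioxobut-3-en-1-yl}-2,3-dihydro-4H-pyran-4-one (acylketene) | CC(C)=CCC/C(C)=C/CC(=C=O)C(=O)CC1=CC(=O)C[C@@H](c2ccc(O[Si](C)(C)C(C)(C)C)cc2)O1 | intermediate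
13 | (2S)-2-[4-(tert-butyldimethylsilyloxy)phenyl]-6-[(2E)-3,7-dimethylocta-2,6-dien-1-yl]-5,7-dihydroxy-2,3-dihydro-4H-chromen-4-one | CC(C)=CCC/C(C)=C/Cc1c(O)cc2c(c1O)C(=O)C[C@@H](c1ccc(O[Si](C)(C)C(C)(C)C)cc1)O2 | intermediate
14 | bonannione A, (2S)-6-[(2E)-3,7-dimethylocta-2,6-dien-1-yl]-5,7-dihydroxy-2-(4-hydroxyphenyl)-2,3-dihydro-4H-chromen-4-one | CC(C)=CCC/C(C)=C/Cc1c(O)cc2c(c1O)C(=O)C[C@@H](c1ccc(O)cc1)O2 | target

**Step count**
Total steps: 6. Longest linear sequence: 5 steps (4 → 5 → 8 → 10 → 13 → 14); step 1 is a one-step side branch that joins at step 4.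

**Steps most likely to fail, with fallbacks**

Step 5 (one-pot closure of rings C and A). The thermal loss of tert-butanol from an α-substituted β-keto ester may be slow, and the ketene may be lost to intermolecular trapping or to acid-induced decarboxylation. The fallback sets out from 10 and comes back at 13, and it replaces the pericyclic cascade by two separate, mechanistically different ring closures. Compound 10 is treated with PPTS in wet CH2Cl2 at 23 °C only, and the dihydropyranone keto ester 11 is isolated. Compound 11 is then cyclised with Mg(OMe)2 in THF/MeOH at 40 °C, a magnesium-chelate-templated Claisen condensation of the vinylogous dienolate carbon onto the ester with tert-butoxide as leaving group, of the kind that converts triketo esters into acylphloroglucinols. The enantiomeric excess of 13 is checked afterwards, because this route is basic. This fallback makes no compound outside the list (F0).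

Step 4 (dianion addition to the lactone). The dianion may instead deprotonate C5 of 8 (ring-opening elimination) or add in conjugate fashion. The fallback sets out from 8 and comes back at 10. Lactone 8 is opened with MeNH(OMe)·HCl/iPrMgCl in THF at −20 °C to the Weinreb amide (2E,5S)-5-hydroxy-N,3-dimethoxy-N-methyl-5-[4-(tert-butyldimethylsilyloxy)phenyl]pent-2-enamide F1. This is silylated with Et3SiCl/imidazole to its triethylsilyl ether F2. Dianion 9 is then acylated by F2 (Weinreb ketone synthesis, which allows neither conjugate addition nor over-addition) to give the triethylsilyl ether of 10, F3. AcOH/THF/H2O at 23 °C removes the triethylsilyl group and returns 10.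

Step 3 (asymmetric hetero-Diels–Alder reaction). The electron-rich aldehyde may react slowly or with insufficient enantioselectivity. The fallback sets out from 6 and comes back at 8, and it replaces the cycloaddition by an aldol/lactonisation/O-methylation sequence. A Ti(OiPr)4/(S)-BINOL-catalysed vinylogous Mukaiyama aldol reaction of 6 with Chan's diene (1-methoxy-1,3-bis(trimethylsilyloxy)buta-1,3-diene), followed by mild acidic work-up, gives methyl (5S)-5-[4-(tert-butyldimethylsilyloxy)phenyl]-5-hydroxy-3-oxopentanoate F4. Catalytic DBU in CH2Cl2 lactonises it to (6S)-6-[4-(tert-butyldimethylsilyloxy)phenyl]oxane-2,4-dione F5. O-Methylation of the enol with Me2SO4/K2CO3 in acetone then gives 8, which is recrystallised as in the main route.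

**Further compounds**
F0 | step 5 | none | none
F1 | step 4 | (2E,5S)-5-hydroxy-N,3-dimethoxy-N-methyl-5-[4-(tert-butyldimethylsilyloxy)phenyl]pent-2-enamide | CON(C)C(=O)/C=C(/OC)C[C@@H](c1ccc(O[Si](C)(C)C(C)(C)C)cc1)O
F2 | step 4 | (2E,5S)-N,3-dimethoxy-N-methyl-5-[4-(tert-butyldimethylsilyloxy)phenyl]-5-(triethylsilyloxy)pent-2-enamide | CON(C)C(=O)/C=C(/OC)C[C@@H](c1ccc(O[Si](C)(C)C(C)(C)C)cc1)O[Si](CC)(CC)CC
F3 | step 4 | tert-butyl (6E,9S)-9-[4-(tert-butyldimethylsilyloxy)phenyl]-2-[(2E)-3,7-dimethylocta-2,6-dien-1-yl]-7-methoxy-3,5-dioxo-9-(triethylsilyloxy)non-6-enoate | CC(C)=CCC/C(C)=C/CC(C(=O)OC(C)(C)C)C(=O)CC(=O)/C=C(/OC)C[C@@H](c1ccc(O[Si](C)(C)C(C)(C)C)cc1)O[Si](CC)(CC)CC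
F4 | step 3 | methyl (5S)-5-[4-(tert-butyldimethylsilyloxy)phenyl]-5-hydroxy-3-oxopentanoate | COC(=O)CC(=O)C[C@@H](c1ccc(O[Si](C)(C)C(C)(C)C)cc1)O
F5 | step 3 | (6S)-6-[4-(tert-butyldimethylsilyloxy)phenyl]oxane-2,4-dione | O=C1CC(=O)C[C@@H](c2ccc(O[Si](C)(C)C(C)(C)C)cc2)O1
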